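Ring C of the upper unit is disconnected at C4–C3 and O1–C2. C4 is attached to C4a of ring A, whose C8a carries O1, so O1=C8a–C4a=C4 can be an ortho-quinone methide; the 2,3-trans-2,4-cis array is then the aryl-endo adduct of an E-alkene. The precursor is an o-hydroxybenzhydrol that already carries the complete benzylated (−)-fisetinidol unit on C4. Under a chiral Brønsted acid it cycloadds to (E)-4-benzyloxystyryl acetate, which brings C2, C3, the C3 oxygen and ring B. This one oxa-[4+2] step closes ring C as the last ring, forms two bonds and sets C2, C3 and C4.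

Key step: step 6

Assumption: (−)-fisetinidol 1 is bought as the natural (2R,3S) flavan-3-ol, and the acid in step 6 is whichever antipode a pilot run shows to give the 4α adduct.

Ring letters used below: upper unit A (benzo), B (4-hydroxyphenyl), C (pyran); lower unit D (benzo), E (catechol), F (pyran).

Step 1
Reactants: 1 (−)-fisetinidol
Product: 2 (2R,3S)-3,7-bis(benzyloxy)-2-[3,4-bis(benzyloxy)phenyl]chromane
Conditions: BnBr (5 equiv), NaH (6 equiv), Bu4NI (cat.), DMF, 0 °C → rt (NaH added last)
Reagents that add atoms: benzyl bromide, BrCc1ccccc1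
Why: Williamson etherification of the three phenols and the secondary 3-OH touches no stereocenter, and having BnBr present before the base should cap the 4'-phenoxide at once so that base-induced opening of ring F and C2 epimerisation are avoided.

Step 2
Reactants: 2 tetra-O-benzylfisetinidol
Product: 3 (2R,3S)-3,7-bis(benzyloxy)-2-[3,4-bis(benzyloxy)phenyl]-6-bromochromane
Conditions: NBS (1.0 equiv), CH2Cl2, −78 → 0 °C
Reagents that add atoms: N-bromosuccinimide, O=C1CCC(=O)N1Br
Why: Electrophilic aromatic bromination should go to C6 of ring D, which is para to O1 and ortho to the 7-benzyloxy group and less hindered than C8, while the catechol-type ring E is much less activated.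

Step 3
Reactants: 3 the 6-bromide; 4 4-(benzyloxy)-2-hydroxybenzaldehyde
Product: 7 [4-(benzyloxy)-2-hydroxyphenyl][(2R,3S)-3,7-bis(benzyloxy)-2-(3,4-bis(benzyloxy)phenyl)chroman-6-yl]methanol (both carbinol epimers), via aryllithium 5 (not isolated), via lithium phenolate 6 (not isolated)
Conditions: 3, n-BuLi, THF, −78 °C; 4 + LiN(SiMe3)2, THF, −78 °C, cannulated in; −78 → −20 °C; aq. NH4Cl
Reagents that add atoms: none
Why: Bromine–lithium exchange followed by 1,2-addition of the aryllithium to the aldehyde, whose acidic phenol is masked as its lithium salt, should give the diarylcarbinol; its new centre need not be controlled because it becomes sp2 in step 6.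

Step 4
Reactants: 8 1-(benzyloxy)-4-ethynylbenzene
Product: 10 potassium (E)-[2-(4-(benzyloxy)phenyl)ethenyl]trifluoroborate, via catechol boronate 9 (not isolated)
Conditions: catecholborane, THF, 70 °C; then KHF2, MeOH–H2O, rt
Reagents that add atoms: catecholborane, B1Oc2ccccc2O1; potassium hydrogen difluoride, F.[F-].[K+]
Why: syn-Hydroboration of the terminal alkyne places boron on the terminal carbon and fixes the E geometry, and KHF2 exchanges the catechol ester for the bench-stable trifluoroborate.

Step 5
Reactants: 10 the alkenyltrifluoroborate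
Product: 11 (E)-2-[4-(benzyloxy)phenyl]ethenyl acetate
Conditions: AcOH, CuBr (10 mol%), DMAP, 4 Å MS, O2 (1 atm), MeCN, 60 °C
Reagents that add atoms: acetic acid, CC(=O)O
Why: Chan–Lam-type oxidative C–O coupling of an alkenyltrifluoroborate with a carboxylic acid should give the enol ester with retention of the E geometry.

Step 6
Reactants: 7 the o-hydroxybenzhydrol; 11 the (E)-enol acetate
Product: 14 (2R,3S,4S)-7-(benzyloxy)-2-[4-(benzyloxy)phenyl]-4-[(2R,3S)-3,7-bis(benzyloxy)-2-(3,4-bis(benzyloxy)phenyl)chroman-6-yl]chroman-3-ol, via quinone methide 12 (not isolated), via 3-O-acetate 13 (not isolated)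
Conditions: 11 (3 equiv), 3,3'-bis(2,4,6-triisopropylphenyl)-BINOL N-triflylphosphoramide (10 mol%) in the antipode that leads to the (2R,3S,4S) adduct 13, 5 Å MS, CH2Cl2, −40 → 0 °C, 7 added slowly; then K2CO3, MeOH–THF, rt
Reagents that add atoms: none
Why: Proposed new method: the acid dehydrates 7 to the E-configured ortho-quinone methide 12, held as a hydrogen-bonded ion pair by the chiral phosphoramide; the acetoxy-bearing alkene carbon of 11 attacks the methide carbon (C4) and the benzylic carbon, whose positive charge the 4-benzyloxyphenyl group carries, is captured by O1, that is an inverse-demand oxa-[4+2] cycloaddition (concerted asynchronous, or Michael/oxa-Michael in the stepwise limit), after which K2CO3/MeOH removes the acetate. The closest known reaction type is the chiral N-triflylphosphoramide- or phosphoric acid-catalysed [4+2] cycloaddition of o-hydroxybenzhydrol-derived ortho-quinone methides with styrenes and trans-anethole to 2,4-diarylchromans; not yet shown is an enol ester reacting in the styrene sense so that it delivers the C3 oxygen. Ring C is closed as the six-membered ring of the [4+2] (in the stepwise limit a 6-endo-trig attack of the phenolic oxygen on the benzylic cation). The C2/C3 trans relation follows from the E geometry of 11 (suprafacial addition; in the stepwise limit from a trans-acetoxonium ion opened with inversion and from the all-equatorial product being the thermodynamic one), the C2/C4 cis relation from the aryl-endo transition state on the E-quinone methide, and the absolute configuration at C4 from the chiral counter-anion shielding one face of the methide, the stereocenters of ring F being too remote to matter. The step needs three selectivities: regiochemistry (the strong 4-benzyloxyphenyl donor outweighs the weak acetoxy donor, so the acetoxy-bearing carbon is the nucleophile), the right oxygen closing the ring (only the ring A hydroxyl is free and O7 of ring D is benzylated, so the isomeric pyran cannot form) and cycloaddition over Friedel–Crafts self-alkylation (excess 11, slow addition of 7, high dilution).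

Step 7
Reactants: 14 the hexa-O-benzyl dimer
Product: 15 (2R,3S,4R)-2-(4-hydroxyphenyl)-4-[(2R,3S)-2-(3,4-dihydroxyphenyl)-3,7-dihydroxychroman-6-yl]chroman-3,7-diol (target)
Conditions: H2 (1 atm), Pd(OH)2/C, THF–MeOH, rt
Reagents that add atoms: none
Why: Neutral hydrogenolysis of the six benzyl ethers should leave the benzylic C2–O1 and C4–aryl bonds and all five stereocenters untouched, as in the standard global debenzylation of benzylated proanthocyanidins.

Compound list
1 | (−)-fisetinidol, (2R,3S)-2-(3,4-dihydroxyphenyl)chromane-3,7-diol | Oc1ccc2c(c1)O[C@H](c1ccc(O)c(O)c1)[C@@H](O)C2 | starting material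
2 | (2R,3S)-3,7-bis(benzyloxy)-2-[3,4-bis(benzyloxy)phenyl]chromane | C(Oc1ccc2c(c1)O[C@H](c1ccc(OCc3ccccc3)c(OCc3ccccc3)c1)[C@@H](OCc1ccccc1)C2)c1ccccc1 | intermediate
3 | (2R,3S)-3,7-bis(benzyloxy)-2-[3,4-bis(benzyloxy)phenyl]-6-bromochromane | Brc1cc2c(cc1OCc1ccccc1)O[C@H](c1ccc(OCc3ccccc3)c(OCc3ccccc3)c1)[C@@H](OCc1ccccc1)C2 | intermediate
4 | 4-(benzyloxy)-2-hydroxybenzaldehyde | O=Cc1ccc(OCc2ccccc2)cc1O | starting material
5 | [(2R,3S)-3,7-bis(benzyloxy)-2-(3,4-bis(benzyloxy)phenyl)chroman-6-yl]lithium | [Li]c1cc2c(cc1OCc1ccccc1)O[C@H](c1ccc(OCc3ccccc3)c(OCc3ccccc3)c1)[C@@H](OCc1ccccc1)C2 | intermediate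
6 | lithium 5-(benzyloxy)-2-formylphenolate | [Li+].[O-]c1cc(OCc2ccccc2)ccc1C=O | intermediate
7 | [4-(benzyloxy)-2-hydroxyphenyl][(2R,3S)-3,7-bis(benzyloxy)-2-(3,4-bis(benzyloxy)phenyl)chroman-6-yl]methanol, both carbinol epimers | OC(c1ccc(OCc2ccccc2)cc1O)c1cc2c(cc1OCc1ccccc1)O[C@H](c1ccc(OCc3ccccc3)c(OCc3ccccc3)c1)[C@@H](OCc1ccccc1)C2 | intermediate
8 | 1-(benzyloxy)-4-ethynylbenzene | C#Cc1ccc(OCc2ccccc2)cc1 | starting material
9 | 2-[(E)-2-(4-(benzyloxy)phenyl)ethenyl]-1,3,2-benzodioxaborole | O1B(/C=C/c2ccc(OCc3ccccc3)cc2)Oc2ccccc12 | intermediate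
10 | potassium (E)-[2-(4-(benzyloxy)phenyl)ethenyl]trifluoroborate | [K+].F[B-](F)(F)/C=C/c1ccc(OCc2ccccc2)cc1 | intermediate
11 | (E)-2-[4-(benzyloxy)phenyl]ethenyl acetate | CC(=O)O/C=C/c1ccc(OCc2ccccc2)cc1 | intermediate
12 | (6E)-3-(benzyloxy)-6-{[(2R,3S)-3,7-bis(benzyloxy)-2-(3,4-bis(benzyloxy)phenyl)chroman-6-yl]methylidene}cyclohexa-2,4-dien-1-one | O=C1C=C(OCc2ccccc2)C=C/C1=C\c1cc2c(cc1OCc1ccccc1)O[C@H](c1ccc(OCc3ccccc3)c(OCc3ccccc3)c1)[C@@H](OCc1ccccc1)C2 | intermediate
13 | (2R,3S,4S)-7-(benzyloxy)-2-[4-(benzyloxy)phenyl]-4-[(2R,3S)-3,7-bis(benzyloxy)-2-(3,4-bis(benzyloxy)phenyl)chroman-6-yl]chroman-3-yl acetate, 2,3-trans-3,4-trans | c1ccccc1COc1ccc([C@H]2Oc3cc(OCc4ccccc4)ccc3[C@@H](c3cc4c(cc3OCc3ccccc3)O[C@H](c3ccc(OCc5ccccc5)c(OCc5ccccc5)c3)[C@@H](OCc3ccccc3)C4)[C@@H]2OC(C)=O)cc1 | intermediate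
14 | (2R,3S,4S)-7-(benzyloxy)-2-[4-(benzyloxy)phenyl]-4-[(2R,3S)-3,7-bis(benzyloxy)-2-(3,4-bis(benzyloxy)phenyl)chroman-6-yl]chroman-3-ol, 2,3-trans-3,4-trans (4S only because the benzyl ether on O7 of ring D changes the CIP ranking; same spatial arrangement as 4R in 15) | c1ccccc1COc1ccc([C@H]2Oc3cc(OCc4ccccc4)ccc3[C@@H](c3cc4c(cc3OCc3ccccc3)O[C@H](c3ccc(OCc5ccccc5)c(OCc5ccccc5)c3)[C@@H](OCc3ccccc3)C4)[C@@H]2O)cc1 | intermediate
15 | (2R,3S,4R)-2-(4-hydroxyphenyl)-4-[(2R,3S)-2-(3,4-dihydroxyphenyl)-3,7-dihydroxychroman-6-yl]chroman-3,7-diol, guibourtinidol-(4α→6)-fisetinidol | Oc1ccc([C@H]2Oc3cc(O)ccc3[C@@H](c3cc4c(cc3O)O[C@H](c3ccc(O)c(O)c3)[C@@H](O)C4)[C@@H]2O)cc1 | target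

Total step count: 7. Longest linear sequence: 5 steps (steps 1, 2, 3, 6, 7); steps 4 and 5 form the second branch.

Steps most likely to fail

1. Step 6 (proposed new method). The enol acetate may add too slowly, so the quinone methide is lost to Friedel–Crafts self-alkylation. The acetoxy group may reverse the regiochemistry. The ion pair may be too loose for face selection. A stepwise path may erode the C3/C4 relationship. The fallback uses known chemistry, sets out from 7 (with 8) and comes back at 14. The quinone methide from 7 is trapped with the alkyne 8 under an achiral acid (TfOH cat. or Sc(OTf)3, CH2Cl2, 0 °C). This is the known oxa-[4+2] route from o-hydroxybenzhydrols and arylacetylenes to 2,4-diaryl-4H-chromenes, and it still closes ring C last. It should give (4S)-7-(benzyloxy)-2-[4-(benzyloxy)phenyl]-4-[(2R,3S)-3,7-bis(benzyloxy)-2-(3,4-bis(benzyloxy)phenyl)chroman-6-yl]-4H-chromene F1 together with its (4R) epimer F2. The two are diastereomers because the lower unit is enantiopure, and would be separated by chromatography. Hydroboration of F1 (BH3·SMe2, THF, 0 °C; then NaOH, H2O2) should place boron on C3 of the enol ether and add anti to the C4 aryl group, so oxidation should give 14 with the 2,3-trans-3,4-trans array.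

2. Step 3. The ortho-benzyloxy aryllithium may undergo proton transfer or anionic rearrangement before it adds, and addition to the electron-rich phenolate aldehyde may be sluggish. The fallback reverses the polarity, sets out from 2 and comes back at 7. Vilsmeier–Haack formylation of 2 (POCl3, DMF, 0 → 60 °C; aq. NaOAc) should give (2R,3S)-3,7-bis(benzyloxy)-2-[3,4-bis(benzyloxy)phenyl]chromane-6-carbaldehyde F3. The cheap partner is then used in excess as lithium 5-(benzyloxy)-2-lithiophenolate F4, made from 2-bromo-5-(benzyloxy)phenol with two equivalents of n-BuLi (Et2O–THF, −78 → 0 °C). Its addition to F3 should give 7 after aq. NH4Cl.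

3. Step 5. Protodeboronation or oxidative homocoupling of the electron-rich alkenylboron species may outrun the C–O coupling. The fallback uses enolisation chemistry, sets out from 8 and comes back at 11. Anti-Markovnikov hydration of 8 by hydroboration with dicyclohexylborane and NaBO3 oxidation should give 2-[4-(benzyloxy)phenyl]acetaldehyde F5. O-Acetylation of its enolate (Ac2O, KOAc, 120 °C) should give 11 together with (Z)-2-[4-(benzyloxy)phenyl]ethenyl acetate F6, from which 11 would be separated by crystallisation or chromatography.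

Further compounds
F1 | step 6 | (4S)-7-(benzyloxy)-2-[4-(benzyloxy)phenyl]-4-[(2R,3S)-3,7-bis(benzyloxy)-2-(3,4-bis(benzyloxy)phenyl)chroman-6-yl]-4H-chromene | c1ccccc1COc1ccc(C2=C[C@H](c3cc4c(cc3OCc3ccccc3)O[C@H](c3ccc(OCc5ccccc5)c(OCc5ccccc5)c3)[C@@H](OCc3ccccc3)C4)c3ccc(OCc4ccccc4)cc3O2)cc1
F2 | step 6 | (4R)-7-(benzyloxy)-2-[4-(benzyloxy)phenyl]-4-[(2R,3S)-3,7-bis(benzyloxy)-2-(3,4-bis(benzyloxy)phenyl)chroman-6-yl]-4H-chromene | c1ccccc1COc1ccc(C2=C[C@@H](c3cc4c(cc3OCc3ccccc3)O[C@H](c3ccc(OCc5ccccc5)c(OCc5ccccc5)c3)[C@@H](OCc3ccccc3)C4)c3ccc(OCc4ccccc4)cc3O2)cc1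
F3 | step 3 | (2R,3S)-3,7-bis(benzyloxy)-2-[3,4-bis(benzyloxy)phenyl]chromane-6-carbaldehyde | O=Cc1cc2c(cc1OCc1ccccc1)O[C@H](c1ccc(OCc3ccccc3)c(OCc3ccccc3)c1)[C@@H](OCc1ccccc1)C2
F4 | step 3 | lithium 5-(benzyloxy)-2-lithiophenolate | [Li]Oc1cc(OCc2ccccc2)ccc1[Li]
F5 | step 5 | 2-[4-(benzyloxy)phenyl]acetaldehyde | O=CCc1ccc(OCc2ccccc2)cc1
F6 | step 5 | (Z)-2-[4-(benzyloxy)phenyl]ethenyl acetate | CC(=O)O/C=C\c1ccc(OCc2ccccc2)cc1
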